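**Retrosynthetic overview** (labdane numbering is used for all intermediates)
1. The target is an ent-labdane; it comes from its bis-silyl ether, whose two rings are closed in one flask from an acyclic enal–ene–yne: first the ring-fusion bond C5–C10 (ring A, 6-exo radical conjugate addition), then C7–C8 (ring B, nickel-mediated aldehyde–alkyne closure).
2. Enabling feature: C5–C6–C7 of ring B is an (E)-enal (C5 = β-carbon, C7 = carbonyl carbon), while C10 and C8 are the inner carbons of a 1,1-disubstituted alkene (C10=C20) and of an ethynyl group that both sit on C9; forming C5–C10 turns the enal into the C7 aldehyde next to C8.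
3. The acyclic precursor comes from (R)-limonene: its stereocentre is C9, its isopropenyl group is C20=C10–C1 (extended by allylic lithiation and oxirane), and its cleaved ring supplies the C8–C17 ethynyl arm and the C11–C14 arm.
4. The C3 carbinol and the C4 gem-dimethyl carbon come from an iridium-catalysed tert-prenylation; C5=C6–C7 comes from cross-metathesis with butenediol.
5. The 13Z enoate comes from the ring-derived methyl ketone via an ynoate and syn-carbocupration.

Key step: step 14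

Assumption: the (R)-SEGPHOS-modified iridium catalyst is taken to give the R carbinol (C3) in step 2; if the sense of induction is the opposite, (S)-SEGPHOS is used and nothing else changes.

Step 1
Reactants: 1 (R)-(+)-limonene; 2 oxirane
Product: 4 4-[(1R)-4-methylcyclohex-3-en-1-yl]pent-4-en-1-ol, via 10-lithiolimonene 3 (not isolated)
Conditions: n-BuLi, TMEDA, 1 (excess), hexane, 23 °C, 16 h; then 2, THF, −78 → 0 °C; H2O
Reagents that add atoms: none
Why: Allylic lithiation of limonene at the isopropenyl methyl group by n-BuLi·TMEDA gives a symmetric 2-substituted allyllithium that opens the epoxide (SN2), so the isopropenyl unit becomes C20=C10–C1 and the ring stereocentre (future C9) is not touched.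

Step 2
Reactants: 4 4-[(1R)-4-methylcyclohex-3-en-1-yl]pent-4-en-1-ol; 5 3-methylbuta-1,2-diene
Product: 6 (4R)-3,3-dimethyl-7-[(1R)-4-methylcyclohex-3-en-1-yl]octa-1,7-dien-4-ol
Conditions: [Ir(cod)Cl]2 (2.5 mol %), (R)-SEGPHOS (5 mol %), Cs2CO3 (20 mol %), 3-nitrobenzoic acid (10 mol %), 5 (3 equiv), THF, 70 °C, sealed tube
Reagents that add atoms: none
Why: Redox-neutral iridium-catalysed transfer-hydrogenative carbonyl reverse prenylation (alcohol dehydrogenation, allene hydrometalation, addition of the dimethylallyl-iridium through its substituted terminus) should set C3 under ligand control and create the C4 gem-dimethyl carbon with a vinyl group as C5.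

Step 3
Reactants: 6 (4R)-3,3-dimethyl-7-[(1R)-4-methylcyclohex-3-en-1-yl]octa-1,7-dien-4-ol; 7 (Z)-but-2-ene-1,4-diol
Product: 8 (2E,5R)-4,4-dimethyl-8-[(1R)-4-methylcyclohex-3-en-1-yl]nona-2,8-diene-1,5-diol
Conditions: second-generation Hoveyda–Grubbs catalyst (5 mol %), 7 (4 equiv), CH2Cl2, 40 °C
Reagents that add atoms: none
Why: Olefin cross-metathesis should engage only the monosubstituted vinyl group (the 1,1-disubstituted and trisubstituted alkenes are inert to the ruthenium carbene), and the quaternary neighbour should enforce the E geometry of C5=C6.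

Step 4
Reactants: 8 (2E,5R)-4,4-dimethyl-8-[(1R)-4-methylcyclohex-3-en-1-yl]nona-2,8-diene-1,5-diol
Product: 9 (2E,5R)-1,5-bis[(tert-butyldimethylsilyl)oxy]-4,4-dimethyl-8-[(1R)-4-methylcyclohex-3-en-1-yl]nona-2,8-diene
Conditions: TBSOTf (2.5 equiv), 2,6-lutidine, CH2Cl2, −78 → 0 °C
Reagents that add atoms: tert-butyldimethylsilyl trifluoromethanesulfonate (TBSOTf), CC(C)(C)[Si](C)(C)OS(=O)(=O)C(F)(F)F
Why: Silylation with the silyl triflate should cap both the primary allylic and the hindered secondary hydroxyl, which is needed for the peracid, amide-base and cuprate steps.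

Step 5
Reactants: 9 (2E,5R)-1,5-bis[(tert-butyldimethylsilyl)oxy]-4,4-dimethyl-8-[(1R)-4-methylcyclohex-3-en-1-yl]nona-2,8-diene
Product: 10 1,2-epoxide of the methylcyclohexene ring of 9 (both epoxide diastereomers)
Conditions: mCPBA (1.05 equiv), NaHCO3, CH2Cl2, −20 °C
Reagents that add atoms: 3-chloroperoxybenzoic acid (mCPBA), OOC(=O)c1cccc(Cl)c1
Why: Prilezhaev epoxidation should take the most electron-rich trisubstituted ring alkene first (the allylic silyl ether alkene is deactivated and hindered), and the epoxide configuration is irrelevant because both carbons become carbonyls.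

Step 6
Reactants: 10 1,2-epoxide of the methylcyclohexene ring of 9
Product: 11 (3R)-3-[(5R,7E)-5,9-bis[(tert-butyldimethylsilyl)oxy]-6,6-dimethylnona-1,7-dien-2-yl]-6-oxoheptanal
Conditions: H5IO6 (1.3 equiv), THF/Et2O, 0 °C
Reagents that add atoms: water, O
Why: Periodic acid should open the epoxide to the glycol and cleave it (Malaprade cleavage) to the C17 aldehyde arm and the methyl ketone arm, leaving the C9 stereocentre, which is β to the aldehyde, untouched.

Step 7
Reactants: 11 (3R)-3-[(5R,7E)-5,9-bis[(tert-butyldimethylsilyl)oxy]-6,6-dimethylnona-1,7-dien-2-yl]-6-oxoheptanal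
Product: 12 (5R)-5-[(5R,7E)-5,9-bis[(tert-butyldimethylsilyl)oxy]-6,6-dimethylnona-1,7-dien-2-yl]-7,7-dimethoxyheptan-2-one
Conditions: HC(OMe)3 (3 equiv), MeOH, PPTS (5 mol %), 0 °C; Et3N quench
Reagents that add atoms: trimethyl orthoformate, COC(OC)OC
Why: Acid-catalysed acetalisation is much faster for the aldehyde than for the methyl ketone, and masking the aldehyde prevents the intramolecular aldol between C8 and the ketone in the basic steps that follow.

Step 8
Reactants: 12 (5R)-5-[(5R,7E)-5,9-bis[(tert-butyldimethylsilyl)oxy]-6,6-dimethylnona-1,7-dien-2-yl]-7,7-dimethoxyheptan-2-one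
Product: 15 methyl (6R)-6-[(5R,7E)-5,9-bis[(tert-butyldimethylsilyl)oxy]-6,6-dimethylnona-1,7-dien-2-yl]-8,8-dimethoxyoct-2-ynoate, via enol phosphate 13 (not isolated), via lithium acetylide 14 (not isolated)
Conditions: LiN(i-Pr)2 (1.05 equiv), THF, −78 °C; ClP(O)(OEt)2, −78 → 23 °C; LiN(i-Pr)2 (2.3 equiv), −78 → 23 °C; ClCO2Me (3 equiv), −78 °C
Reagents that add atoms: methyl chloroformate, COC(=O)Cl
Why: Kinetic deprotonation at the ketone methyl group, O-phosphorylation, base-induced E2 elimination of the enol phosphate and acylation of the resulting alkynyllithium should give the ynoate in one flask, the former ketone methyl becoming C14.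

Step 9
Reactants: 15 methyl (6R)-6-[(5R,7E)-5,9-bis[(tert-butyldimethylsilyl)oxy]-6,6-dimethylnona-1,7-dien-2-yl]-8,8-dimethoxyoct-2-ynoate
Product: 16 methyl (2Z,6R)-6-[(5R,7E)-5,9-bis[(tert-butyldimethylsilyl)oxy]-6,6-dimethylnona-1,7-dien-2-yl]-8,8-dimethoxy-3-methyloct-2-enoate
Conditions: Me2CuLi (2.0 equiv), THF, −78 °C; MeOH at −78 °C, then aq. NH4Cl
Reagents that add atoms: lithium dimethylcuprate, [Li+].C[Cu-]C
Why: Syn-carbocupration of the 2-alkynoate by the Gilman cuprate and stereoretentive protonation of the vinylcopper at −78 °C should place the new methyl cis to the vinylic hydrogen and therefore the chain cis to the ester (13Z).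

Step 10
Reactants: 16 methyl (2Z,6R)-6-[(5R,7E)-5,9-bis[(tert-butyldimethylsilyl)oxy]-6,6-dimethylnona-1,7-dien-2-yl]-8,8-dimethoxy-3-methyloct-2-enoate
Product: 17 methyl (2Z,6R)-6-[(5R,7E)-5,9-bis[(tert-butyldimethylsilyl)oxy]-6,6-dimethylnona-1,7-dien-2-yl]-3-methyl-8-oxooct-2-enoate
Conditions: PPTS (10 mol %), acetone/H2O (10:1), 40 °C
Reagents that add atoms: water, O
Why: Mild acid-catalysed acetal hydrolysis in wet acetone should release the aldehyde without solvolysis of the silyl ethers or isomerisation of the enoate.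

Step 11
Reactants: 17 methyl (2Z,6R)-6-[(5R,7E)-5,9-bis[(tert-butyldimethylsilyl)oxy]-6,6-dimethylnona-1,7-dien-2-yl]-3-methyl-8-oxooct-2-enoate
Product: 19 methyl (2Z,6S)-6-[(5R,7E)-5,9-bis[(tert-butyldimethylsilyl)oxy]-6,6-dimethylnona-1,7-dien-2-yl]-3-methyloct-2-en-7-ynoate, via alkenyl nonaflate 18 (not isolated)
Conditions: C4F9SO2F (1.5 equiv), phosphazene base P2-Et (3 equiv), DMF, −20 → 23 °C
Reagents that add atoms: none
Why: O-sulfonylation of the aldehyde enolate (the most acidic C–H in the molecule) followed by base-induced E2 elimination of nonaflate is a one-flask, non-homologating conversion of an enolisable aldehyde into the terminal alkyne, so C8 and C17 keep the ring carbons of limonene.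

Step 12
Reactants: 19 methyl (2Z,6S)-6-[(5R,7E)-5,9-bis[(tert-butyldimethylsilyl)oxy]-6,6-dimethylnona-1,7-dien-2-yl]-3-methyloct-2-en-7-ynoate
Product: 20 methyl (2Z,6S)-6-[(5R,7E)-5-[(tert-butyldimethylsilyl)oxy]-9-hydroxy-6,6-dimethylnona-1,7-dien-2-yl]-3-methyloct-2-en-7-ynoate
Conditions: PPTS (0.2 equiv), MeOH, 23 °C
Reagents that add atoms: none
Why: Acid-catalysed methanolysis should cleave the primary allylic silyl ether much faster than the secondary one, which is shielded by the adjacent quaternary carbon.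

Step 13
Reactants: 20 methyl (2Z,6S)-6-[(5R,7E)-5-[(tert-butyldimethylsilyl)oxy]-9-hydroxy-6,6-dimethylnona-1,7-dien-2-yl]-3-methyloct-2-en-7-ynoate
Product: 21 methyl (2Z,6S)-6-[(5R,7E)-5-[(tert-butyldimethylsilyl)oxy]-6,6-dimethyl-9-oxonona-1,7-dien-2-yl]-3-methyloct-2-en-7-ynoate
Conditions: MnO2 (15 equiv), CH2Cl2, 23 °C
Reagents that add atoms: none
Why: Allylic oxidation with MnO2 is selective for the allylic alcohol and should give the (E)-enal, which cannot enolise because C4 is quaternary.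

Step 14
Reactants: 21 methyl (2Z,6S)-6-[(5R,7E)-5-[(tert-butyldimethylsilyl)oxy]-6,6-dimethyl-9-oxonona-1,7-dien-2-yl]-3-methyloct-2-en-7-ynoate
Product: 23 methyl (3R,5S,7R,9S,10R,13Z)-3-[(tert-butyldimethylsilyl)oxy]-7-[(triethylsilyl)oxy]labda-8(17),13-dien-15-oate, via ring A aldehyde 22 (not isolated)
Conditions: Fe(acac)3 (0.3 equiv), PhSiH3 (2.5 equiv), EtOH (0.01 M), 60 °C; then EtOH removed under argon and, in the same flask, Ni(COD)2 (0.2 equiv), PBu3 (0.4 equiv), Et3SiH (5 equiv), THF, 23 °C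
Reagents that add atoms: triethylsilane, CC[SiH](CC)CC
Why: The iron hydride formed from Fe(acac)3 and PhSiH3 transfers a hydrogen atom to the only electron-rich alkene (C10=C20), and the tertiary C10 radical closes ring A by 6-exo-trig Giese addition to the enal β-carbon C5; reduction of the α-formyl radical and protonation then release the C7 aldehyde 22 next to the ethynyl group. In the same flask zerovalent nickel couples this aldehyde with the alkyne through an oxanickelacyclopentene (6-exo-dig closure of ring B at C8), and σ-bond metathesis with Et3SiH followed by C–H reductive elimination gives the exocyclic methylene and the C7 silyl ether. The closest known reaction types are the iron-mediated reductive olefin–enone coupling that builds congested quaternary centres and the nickel-catalysed reductive cyclisation of ynals with silanes. C5 and C10 should be set in a chair transition state in which the C3 silyloxy group and the enal arm are equatorial and the small methyl, not the branched C9 substituent, is axial beside the axial C4 methyl, which gives the trans ring fusion relative to C3. C7 should be set by the planar nickelacycle, which holds the C7–O bond in the plane of the forming C8=C17 alkene, that is equatorial on the chair of ring B whose limonene-derived C9 side chain is equatorial. The step needs chemoselectivity (hydrogen-atom transfer to C10=C20 only, and ring B closure only after ring A has brought C7 and C8 together), which is secured by the electron-poor enal and enoate, by the inertness of the terminal alkyne to the iron hydride and by the order of addition.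

Step 15
Reactants: 23 methyl (3R,5S,7R,9S,10R,13Z)-3-[(tert-butyldimethylsilyl)oxy]-7-[(triethylsilyl)oxy]labda-8(17),13-dien-15-oate
Product: 24 methyl (3R,5S,7R,9S,10R,13Z)-3,7-dihydroxylabda-8(17),13-dien-15-oate
Conditions: HF·pyridine, THF, 0 → 23 °C
Reagents that add atoms: none
Why: Fluoride-mediated desilylation under non-basic conditions should remove both silyl ethers without touching the Z-enoate or the allylic alcohol.

**Compound list**
1 | (R)-(+)-limonene | C=C(C)[C@@H]1CCC(C)=CC1 | starting material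
2 | oxirane | C1CO1 | starting material
3 | 10-lithiolimonene (not isolated) | [Li]CC(=C)[C@@H]1CCC(C)=CC1 | intermediate
4 | 4-[(1R)-4-methylcyclohex-3-en-1-yl]pent-4-en-1-ol | OCCCC(=C)[C@@H]1CCC(C)=CC1 | intermediate
5 | 3-methylbuta-1,2-diene | CC(C)=C=C | starting material
6 | (4R)-3,3-dimethyl-7-[(1R)-4-methylcyclohex-3-en-1-yl]octa-1,7-dien-4-ol | C=CC(C)(C)[C@H](O)CCC(=C)[C@@H]1CCC(C)=CC1 | intermediate
7 | (Z)-but-2-ene-1,4-diol | OC/C=C\CO | starting material
8 | (2E,5R)-4,4-dimethyl-8-[(1R)-4-methylcyclohex-3-en-1-yl]nona-2,8-diene-1,5-diol | OC/C=C/C(C)(C)[C@H](O)CCC(=C)[C@@H]1CCC(C)=CC1 | intermediate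
9 | (2E,5R)-1,5-bis[(tert-butyldimethylsilyl)oxy]-4,4-dimethyl-8-[(1R)-4-methylcyclohex-3-en-1-yl]nona-2,8-diene | CC(C)(C)[Si](C)(C)OC/C=C/C(C)(C)[C@H](O[Si](C)(C)C(C)(C)C)CCC(=C)[C@@H]1CCC(C)=CC1 | intermediate
10 | 1,2-epoxide of the methylcyclohexene ring of 9 (both epoxide diastereomers) | CC(C)(C)[Si](C)(C)OC/C=C/C(C)(C)[C@H](O[Si](C)(C)C(C)(C)C)CCC(=C)[C@@H]1CCC2(C)OC2C1 | intermediate
11 | (3R)-3-[(5R,7E)-5,9-bis[(tert-butyldimethylsilyl)oxy]-6,6-dimethylnona-1,7-dien-2-yl]-6-oxoheptanal | CC(C)(C)[Si](C)(C)OC/C=C/C(C)(C)[C@H](O[Si](C)(C)C(C)(C)C)CCC(=C)[C@@H](CC=O)CCC(C)=O | intermediate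
12 | (5R)-5-[(5R,7E)-5,9-bis[(tert-butyldimethylsilyl)oxy]-6,6-dimethylnona-1,7-dien-2-yl]-7,7-dimethoxyheptan-2-one | CC(C)(C)[Si](C)(C)OC/C=C/C(C)(C)[C@H](O[Si](C)(C)C(C)(C)C)CCC(=C)[C@@H](CC(OC)OC)CCC(C)=O | intermediate
13 | kinetic enol diethyl phosphate of 12 (hept-1-en-2-yl diethyl phosphate; not isolated) | CC(C)(C)[Si](C)(C)OC/C=C/C(C)(C)[C@H](O[Si](C)(C)C(C)(C)C)CCC(=C)[C@@H](CC(OC)OC)CCC(=C)OP(=O)(OCC)OCC | intermediate
14 | lithium acetylide of the terminal alkyne formed from 13 (not isolated) | CC(C)(C)[Si](C)(C)OC/C=C/C(C)(C)[C@H](O[Si](C)(C)C(C)(C)C)CCC(=C)[C@@H](CC(OC)OC)CCC#C[Li] | intermediate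
15 | methyl (6R)-6-[(5R,7E)-5,9-bis[(tert-butyldimethylsilyl)oxy]-6,6-dimethylnona-1,7-dien-2-yl]-8,8-dimethoxyoct-2-ynoate | CC(C)(C)[Si](C)(C)OC/C=C/C(C)(C)[C@H](O[Si](C)(C)C(C)(C)C)CCC(=C)[C@@H](CC(OC)OC)CCC#CC(=O)OC | intermediate
16 | methyl (2Z,6R)-6-[(5R,7E)-5,9-bis[(tert-butyldimethylsilyl)oxy]-6,6-dimethylnona-1,7-dien-2-yl]-8,8-dimethoxy-3-methyloct-2-enoate | CC(C)(C)[Si](C)(C)OC/C=C/C(C)(C)[C@H](O[Si](C)(C)C(C)(C)C)CCC(=C)[C@@H](CC(OC)OC)CC/C(C)=C\C(=O)OC | intermediate
17 | methyl (2Z,6R)-6-[(5R,7E)-5,9-bis[(tert-butyldimethylsilyl)oxy]-6,6-dimethylnona-1,7-dien-2-yl]-3-methyl-8-oxooct-2-enoate | CC(C)(C)[Si](C)(C)OC/C=C/C(C)(C)[C@H](O[Si](C)(C)C(C)(C)C)CCC(=C)[C@@H](CC=O)CC/C(C)=C\C(=O)OC | intermediate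
18 | alkenyl nonaflate of 17: methyl (2Z,6R)-6-[(5R,7E)-5,9-bis[(tert-butyldimethylsilyl)oxy]-6,6-dimethylnona-1,7-dien-2-yl]-3-methyl-8-[(nonafluorobutylsulfonyl)oxy]octa-2,7-dienoate (7E/7Z mixture; not isolated) | CC(C)(C)[Si](C)(C)OC/C=C/C(C)(C)[C@H](O[Si](C)(C)C(C)(C)C)CCC(=C)[C@@H](C=COS(=O)(=O)C(F)(F)C(F)(F)C(F)(F)C(F)(F)F)CC/C(C)=C\C(=O)OC | intermediate
19 | methyl (2Z,6S)-6-[(5R,7E)-5,9-bis[(tert-butyldimethylsilyl)oxy]-6,6-dimethylnona-1,7-dien-2-yl]-3-methyloct-2-en-7-ynoate | CC(C)(C)[Si](C)(C)OC/C=C/C(C)(C)[C@H](O[Si](C)(C)C(C)(C)C)CCC(=C)[C@@H](C#C)CC/C(C)=C\C(=O)OC | intermediate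
20 | methyl (2Z,6S)-6-[(5R,7E)-5-[(tert-butyldimethylsilyl)oxy]-9-hydroxy-6,6-dimethylnona-1,7-dien-2-yl]-3-methyloct-2-en-7-ynoate | OC/C=C/C(C)(C)[C@H](O[Si](C)(C)C(C)(C)C)CCC(=C)[C@@H](C#C)CC/C(C)=C\C(=O)OC | intermediate
21 | methyl (2Z,6S)-6-[(5R,7E)-5-[(tert-butyldimethylsilyl)oxy]-6,6-dimethyl-9-oxonona-1,7-dien-2-yl]-3-methyloct-2-en-7-ynoate | O=C/C=C/C(C)(C)[C@H](O[Si](C)(C)C(C)(C)C)CCC(=C)[C@@H](C#C)CC/C(C)=C\C(=O)OC | intermediate
22 | ring A aldehyde: methyl (2Z,6R)-6-[(1S,2S,4R)-4-[(tert-butyldimethylsilyl)oxy]-1,3,3-trimethyl-2-(2-oxoethyl)cyclohexyl]-3-methyloct-2-en-7-ynoate (not isolated) | O=CC[C@@H]1C(C)(C)[C@H](O[Si](C)(C)C(C)(C)C)CC[C@@]1(C)[C@@H](C#C)CC/C(C)=C\C(=O)OC | intermediate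
23 | methyl (3R,5S,7R,9S,10R,13Z)-3-[(tert-butyldimethylsilyl)oxy]-7-[(triethylsilyl)oxy]labda-8(17),13-dien-15-oate | C=C1[C@H](O[Si](CC)(CC)CC)C[C@@H]2C(C)(C)[C@H](O[Si](C)(C)C(C)(C)C)CC[C@@]2(C)[C@@H]1CC/C(C)=C\C(=O)OC | intermediate
24 | methyl (3R,5S,7R,9S,10R,13Z)-3,7-dihydroxylabda-8(17),13-dien-15-oate (methyl ent-3β,7β-dihydroxylabda-8(17),13Z-dien-15-oate; both hydroxyls equatorial) | C=C1[C@H](O)C[C@@H]2C(C)(C)[C@H](O)CC[C@@]2(C)[C@@H]1CC/C(C)=C\C(=O)OC | target

**Total step count:** 15. **Longest linear sequence:** 15 steps from (R)-limonene 1 (the route is fully linear).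

**Steps most likely to fail**

Step 14. The two stages of the relay may interfere: iron and siloxane residues may deactivate the zerovalent nickel catalyst, so that the second closure stalls at the ring A aldehyde. The fallback sets out from 21. Only the Fe(acac)3/PhSiH3 stage is run and 22 is isolated. Ring B is then closed by a different mechanism, a samarium ketyl–alkyne 6-exo-dig radical cyclisation (SmI2, HMPA, t-BuOH, THF, −78 → 0 °C), which should give methyl (3R,5S,7R,9S,10R,13Z)-3-[(tert-butyldimethylsilyl)oxy]-7-hydroxylabda-8(17),13-dien-15-oate F1. HF·pyridine under the conditions of step 15 then cleaves the remaining silyl ether, and the fallback comes back to the route at 24.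

Step 11. The strongly basic phosphazene medium may move the Z-enoate double bond out of conjugation, or isomerise the new alkyne to an allene through the allylic and propargylic C9–H. The fallback sets out from 17 and forms the alkyne by non-basic selenoxide syn-eliminations. PhSeH (2.2 equiv) and ZnCl2 in CH2Cl2 should give the selenoacetal methyl (2Z,6R)-6-[(5R,7E)-5,9-bis[(tert-butyldimethylsilyl)oxy]-6,6-dimethylnona-1,7-dien-2-yl]-3-methyl-8,8-bis(phenylselanyl)oct-2-enoate F2. Oxidation with mCPBA (1 equiv, −78 °C) and warming with i-Pr2NH should give the vinyl selenide methyl (2Z,6R,7E)-6-[(5R,7E)-5,9-bis[(tert-butyldimethylsilyl)oxy]-6,6-dimethylnona-1,7-dien-2-yl]-3-methyl-8-(phenylselanyl)octa-2,7-dienoate F3. A second oxidation (mCPBA, −78 °C) and heating with DABCO in toluene should eliminate the vinyl selenoxide and return to the route at 19.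

Step 3. Conversion of the vinyl group may be low because it is shielded by the quaternary C4, and ruthenium hydride species may isomerise the allylic diol partner and kill the catalyst. The fallback sets out from 4 and builds C3–C7 without metathesis:
- Dess–Martin periodinane should give 4-[(1R)-4-methylcyclohex-3-en-1-yl]pent-4-enal F4.
- An asymmetric Mukaiyama aldol addition of 1-methoxy-2-methyl-1-(trimethylsilyloxy)prop-1-ene, promoted by the N-tosylvaline-derived oxazaborolidinone (1 equiv, from N-tosylvaline and BH3·THF, valine antipode chosen for 3R; CH2Cl2, −78 °C), should give methyl (3R)-3-hydroxy-2,2-dimethyl-6-[(1R)-4-methylcyclohex-3-en-1-yl]hept-6-enoate F5.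
- LiAlH4 should give (3R)-2,2-dimethyl-6-[(1R)-4-methylcyclohex-3-en-1-yl]hept-6-ene-1,3-diol F6.
- TEMPO/PhI(OAc)2 should oxidise only the primary alcohol to (3R)-3-hydroxy-2,2-dimethyl-6-[(1R)-4-methylcyclohex-3-en-1-yl]hept-6-enal F7.
- A Wittig reaction with Ph3P=CHCO2Me (toluene, 80 °C) should give methyl (2E,5R)-5-hydroxy-4,4-dimethyl-8-[(1R)-4-methylcyclohex-3-en-1-yl]nona-2,8-dienoate F8.
- i-Bu2AlH (CH2Cl2, −78 °C) reduces the ester, and the fallback comes back to the route at 8.

Further compounds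
F1 | step 14 | methyl (3R,5S,7R,9S,10R,13Z)-3-[(tert-butyldimethylsilyl)oxy]-7-hydroxylabda-8(17),13-dien-15-oate | C=C1[C@H](O)C[C@@H]2C(C)(C)[C@H](O[Si](C)(C)C(C)(C)C)CC[C@@]2(C)[C@@H]1CC/C(C)=C\C(=O)OC
F2 | step 11 | methyl (2Z,6R)-6-[(5R,7E)-5,9-bis[(tert-butyldimethylsilyl)oxy]-6,6-dimethylnona-1,7-dien-2-yl]-3-methyl-8,8-bis(phenylselanyl)oct-2-enoate | CC(C)(C)[Si](C)(C)OC/C=C/C(C)(C)[C@H](O[Si](C)(C)C(C)(C)C)CCC(=C)[C@@H](CC([Se]c1ccccc1)[Se]c1ccccc1)CC/C(C)=C\C(=O)OC
F3 | step 11 | methyl (2Z,6R,7E)-6-[(5R,7E)-5,9-bis[(tert-butyldimethylsilyl)oxy]-6,6-dimethylnona-1,7-dien-2-yl]-3-methyl-8-(phenylselanyl)octa-2,7-dienoate | CC(C)(C)[Si](C)(C)OC/C=C/C(C)(C)[C@H](O[Si](C)(C)C(C)(C)C)CCC(=C)[C@@H](/C=C/[Se]c1ccccc1)CC/C(C)=C\C(=O)OC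
F4 | step 3 | 4-[(1R)-4-methylcyclohex-3-en-1-yl]pent-4-enal | O=CCCC(=C)[C@@H]1CCC(C)=CC1
F5 | step 3 | methyl (3R)-3-hydroxy-2,2-dimethyl-6-[(1R)-4-methylcyclohex-3-en-1-yl]hept-6-enoate | COC(=O)C(C)(C)[C@H](O)CCC(=C)[C@@H]1CCC(C)=CC1
F6 | step 3 | (3R)-2,2-dimethyl-6-[(1R)-4-methylcyclohex-3-en-1-yl]hept-6-ene-1,3-diol | OCC(C)(C)[C@H](O)CCC(=C)[C@@H]1CCC(C)=CC1
F7 | step 3 | (3R)-3-hydroxy-2,2-dimethyl-6-[(1R)-4-methylcyclohex-3-en-1-yl]hept-6-enal | O=CC(C)(C)[C@H](O)CCC(=C)[C@@H]1CCC(C)=CC1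
F8 | step 3 | methyl (2E,5R)-5-hydroxy-4,4-dimethyl-8-[(1R)-4-methylcyclohex-3-en-1-yl]nona-2,8-dienoate | COC(=O)/C=C/C(C)(C)[C@H](O)CCC(=C)[C@@H]1CCC(C)=CC1
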